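**Assumption:** the target has no stereocentre and no stable chirality axis (the C1 aryl group is para-substituted), so it is a single achiral compound and no enantiocontrol is needed.

**Retrosynthetic overview**
- Target ← its heptamethyl ether by global O-demethylation (last step).
- The only ring formed in the route is the second naphthalene ring (C1–C4). It is closed by a double aldol condensation (C3=C4, then C1=C2) of 1,4-bis(2,4-dimethoxyphenyl)butane-1,4-dione with 2-(4-methoxybenzoyl)-4,5-dimethoxybenzaldehyde. All other rings are bought.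
- The 1,4-diketone ← two acyl-anion (Breslow intermediate) additions of 2,4-dimethoxybenzaldehyde to divinyl sulfone, which serves as a CH2–CH2 dication equivalent. Both aroyl–carbon bonds are made this way, in the same flask as the annulation.
- The keto-aldehyde ← 2-bromo-4,5-dimethoxybenzaldehyde by in situ aldehyde masking, Br–Li exchange and Weinreb acylation.

**Route**

Step 1
Reactants: 1 2-bromo-4,5-dimethoxybenzaldehyde; 2 N,4-dimethoxy-N-methylbenzamide
Product: 6 2-(4-methoxybenzoyl)-4,5-dimethoxybenzaldehyde, via lithium amino alkoxide 3 (not isolated), via aryllithium 4 (not isolated), via dilithium tetrahedral adduct 5 (not isolated)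
Conditions: morpholine (1.1 equiv), n-BuLi (1.1 equiv), THF, −78 °C; add 1, −78 → −40 °C; n-BuLi (1.1 equiv), −78 °C; add 2, −78 → 0 °C; 1 M aq. HCl, rt
Reagents that add atoms: none
Why: Lithium morpholide masks the aldehyde in situ as an α-amino alkoxide, bromine–lithium exchange gives an aryllithium that the Weinreb amide acylates only once (chelated tetrahedral adduct), and acid work-up releases both carbonyl groups; no stereocentre remains in 6.

Step 2
Reactants: 7 2,4-dimethoxybenzaldehyde (2.0 equiv); 8 divinyl sulfone (1.0 equiv); 6 2-(4-methoxybenzoyl)-4,5-dimethoxybenzaldehyde (1.0 equiv, added in the second stage)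
Product: 13 2,3-bis(2,4-dimethoxybenzoyl)-6,7-dimethoxy-1-(4-methoxyphenyl)naphthalene, via keto sulfone 9 (not isolated), via aryl vinyl ketone 10 (not isolated), via 1,4-diketone 11 (not isolated), via arylidene diketone 12 (not isolated)
Conditions: 3-ethyl-5-(2-hydroxyethyl)-4-methylthiazolium bromide (20 mol%), Et3N (1.3 equiv), 1,4-dioxane, 80 °C, until 7 is consumed; then 6, KOH (3 equiv), EtOH, 80 °C; aq. HCl work-up
Reagents that add atoms: none
Why: Proposed new method: the thiazol-2-ylidene converts 7 into its Breslow intermediate (acyl anion equivalent), which adds to divinyl sulfone in a Stetter reaction to give 9, E1cB loss of ethenesulfinate unveils enone 10 for a second Stetter addition to give 11, and hydroxide then drives an aldol condensation of 11 with the aldehyde of 6 to give (E)-12 (aryl cis to the remaining CH2) followed by an intramolecular aldol condensation onto the diaryl ketone with aromatisation as the driving force, the closest known reactions being the thiazolium-catalysed synthesis of symmetrical 1,4-diketones from aldehydes and divinyl sulfone and the base-mediated double aldol benzannulation of phthalaldehydes with 1,4-diketones (pentacenequinone type); no stereocentre is formed.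

Step 3
Reactants: 13 2,3-bis(2,4-dimethoxybenzoyl)-6,7-dimethoxy-1-(4-methoxyphenyl)naphthalene
Product: 14 2,3-bis(2,4-dihydroxybenzoyl)-1-(4-hydroxyphenyl)naphthalene-6,7-diol
Conditions: BBr3 (14 equiv), CH2Cl2, −78 °C → rt, N2; then ice-water, 0 °C
Reagents that add atoms: none
Why: Lewis-acid ether cleavage, in which BBr3 coordinates each aryl methyl ether oxygen and bromide removes the methyl group by SN2 (the two ethers ortho to the carbonyl groups go first through chelation), and hydrolysis frees the seven phenols while the diaryl ketones are untouched; no stereocentre is present.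

**Compound list**
1 | 2-bromo-4,5-dimethoxybenzaldehyde | COc1cc(Br)c(C=O)cc1OC | starting material
2 | N,4-dimethoxy-N-methylbenzamide | CON(C)C(=O)c1ccc(OC)cc1 | starting material
3 | lithium (2-bromo-4,5-dimethoxyphenyl)(morpholin-4-yl)methanolate (racemic) | [Li+].[O-]C(N1CCOCC1)c1cc(OC)c(OC)cc1Br | intermediate
4 | lithium (2-lithio-4,5-dimethoxyphenyl)(morpholin-4-yl)methanolate (racemic) | [Li+].[O-]C(N1CCOCC1)c1cc(OC)c(OC)cc1[Li] | intermediate
5 | dilithium adduct of 4 with 2: [2-(morpholin-4-yl-oxidomethyl)-4,5-dimethoxyphenyl](4-methoxyphenyl)[methoxy(methyl)amino]methanolate (diastereomer mixture) | [Li+].[Li+].[O-]C(N1CCOCC1)c1cc(OC)c(OC)cc1C([O-])(N(C)OC)c1ccc(OC)cc1 | intermediate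
6 | 2-(4-methoxybenzoyl)-4,5-dimethoxybenzaldehyde | COc1ccc(C(=O)c2cc(OC)c(OC)cc2C=O)cc1 | intermediate
7 | 2,4-dimethoxybenzaldehyde | COc1ccc(C=O)c(OC)c1 | starting material
8 | divinyl sulfone | C=CS(=O)(=O)C=C | starting material
9 | 1-(2,4-dimethoxyphenyl)-3-(ethenylsulfonyl)propan-1-one | COc1ccc(C(=O)CCS(=O)(=O)C=C)c(OC)c1 | intermediate
10 | 1-(2,4-dimethoxyphenyl)prop-2-en-1-one | COc1ccc(C(=O)C=C)c(OC)c1 | intermediate
11 | 1,4-bis(2,4-dimethoxyphenyl)butane-1,4-dione | COc1ccc(C(=O)CCC(=O)c2ccc(OC)cc2OC)c(OC)c1 | intermediate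
12 | (E)-2-{[4,5-dimethoxy-2-(4-methoxybenzoyl)phenyl]methylidene}-1,4-bis(2,4-dimethoxyphenyl)butane-1,4-dione | COc1ccc(C(=O)/C(CC(=O)c2ccc(OC)cc2OC)=C/c2cc(OC)c(OC)cc2C(=O)c2ccc(OC)cc2)c(OC)c1 | intermediate
13 | 2,3-bis(2,4-dimethoxybenzoyl)-6,7-dimethoxy-1-(4-methoxyphenyl)naphthalene | COc1ccc(C(=O)c2cc3cc(OC)c(OC)cc3c(-c3ccc(OC)cc3)c2C(=O)c2ccc(OC)cc2OC)c(OC)c1 | intermediate
14 | 2,3-bis(2,4-dihydroxybenzoyl)-1-(4-hydroxyphenyl)naphthalene-6,7-diol (CNP0304576.0) | O=C(c1ccc(O)cc1O)c1cc2cc(O)c(O)cc2c(-c2ccc(O)cc2)c1C(=O)c1ccc(O)cc1O | target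

**Step count**
Total steps: 3. Longest linear sequence: 3 (1 → 6 → 13 → 14).

**Steps most likely to fail, with fallbacks**

Step 2 is the most exposed. The Breslow intermediate of the electron-rich, ortho-substituted aldehyde 7 forms slowly. Keto sulfone 9 may take up a second acyl unit before it eliminates, which wastes aldehyde. The final aldol closure onto a hindered diaryl ketone may stall at 12. The fallback gives up the acyl-anion construction and makes the central CH2–CH2 bond by oxidative enolate coupling instead. It sets out from 7: MeMgBr (THF, 0 °C) gives 1-(2,4-dimethoxyphenyl)ethanol F1, and MnO2 (CH2Cl2, rt) gives 1-(2,4-dimethoxyphenyl)ethanone F2. F2 is itself a cheap catalogue compound and would in practice be bought. Its lithium enolate (LiN(i-Pr)2, THF, −78 °C) is dimerised with CuCl2 in DMF (−78 °C → rt), and the fallback comes back to the route at 11. Here 11 is isolated by crystallisation and condensed with 6 in a separate flask (KOH, EtOH, 80 °C) to give 13.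

Step 3 is next. Sevenfold demethylation of a hindered polyketone may stop at partly methylated material, and the catechol product is air-sensitive. The fallback is a staged cleavage that sets out from 13. BCl3 (CH2Cl2, 0 °C) removes only the two methyl ethers ortho to the carbonyl groups through six-membered boron chelates, giving 2,3-bis(2-hydroxy-4-methoxybenzoyl)-6,7-dimethoxy-1-(4-methoxyphenyl)naphthalene F3. The remaining five ethers are then cleaved in molten pyridinium chloride (190 °C, N2), and the fallback comes back to the route at 14.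

Step 1 is the least risky of the three. The lithiated amino alkoxide 4 may be quenched or may be alkylated by the 1-bromobutane formed in the exchange, and acylation next to the bulky masked aldehyde may be slow. The fallback reverses the roles of the two carbonyl carbons and sets out from 1. 4-MeOC6H4MgBr (THF, 0 °C) adds to the aldehyde to give (2-bromo-4,5-dimethoxyphenyl)(4-methoxyphenyl)methanol F4. MnO2 (CH2Cl2, rt) gives (2-bromo-4,5-dimethoxyphenyl)(4-methoxyphenyl)methanone F5. Palladium-catalysed reductive carbonylation of the aryl bromide (Pd(OAc)2, di(1-adamantyl)-n-butylphosphine, CO/H2, TMEDA, toluene, 100 °C) then installs the formyl group, and the fallback comes back to the route at 6.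

**Further compounds**
F1 | step 2 | 1-(2,4-dimethoxyphenyl)ethanol (racemic) | COc1ccc(C(C)O)c(OC)c1
F2 | step 2 | 1-(2,4-dimethoxyphenyl)ethanone | COc1ccc(C(C)=O)c(OC)c1
F3 | step 3 | 2,3-bis(2-hydroxy-4-methoxybenzoyl)-6,7-dimethoxy-1-(4-methoxyphenyl)naphthalene | COc1ccc(C(=O)c2cc3cc(OC)c(OC)cc3c(-c3ccc(OC)cc3)c2C(=O)c2ccc(OC)cc2O)c(O)c1
F4 | step 1 | (2-bromo-4,5-dimethoxyphenyl)(4-methoxyphenyl)methanol (racemic) | COc1ccc(C(O)c2cc(OC)c(OC)cc2Br)cc1
F5 | step 1 | (2-bromo-4,5-dimethoxyphenyl)(4-methoxyphenyl)methanone | COc1ccc(C(=O)c2cc(OC)c(OC)cc2Br)cc1
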